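Readings and results are simulated on assumed constants, and the scatter is random.

The vessel is a closed, stirred flask of constant volume, in which solid substrate, none of it in solution at the start, meets coupling partner.

| setting | birch | cedar | flask |
|---|---|---|---|
| solid substrate | 0.075 M | 0.037 M | 0.075 M |
| coupling partner | 1.2 equiv | 1.2 equiv | 1.20 equiv |
| temperature | 70 °C | 76 °C | 70 °C |
| remark | the very flask that is asked about, followed so far | run made earlier |  |
| time |  |  | 2.0 d |

| birch: time / h | birch: target / % | cedar: time / h | cedar: target / % |
|---|---|---|---|
| 8.00 | 42.5 | 1.33 | 38.5 |
| 15.0 | 37.4 | 2.50 | 38.0 |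
| 25.0 | 36.2 | 5.00 | 34.0 |
| 30.0 | 36.1 | 10.0 | 32.0 |
| 40.0 | 35.7 | 20.0 | 31.0 |

(scatter of a reading: 0.3 percentage points)

- spring: at 2.0 d add coupling partner, 100% of the amount charged, then wait 4.0 d
- midnight: at 2.0 d raise the temperature by 20 K, then wait 4.0 d
- noon: change nothing and wait 4.0 d more

- additions leave the volume as it is
- the analysis behind the earlier runs scatters by 0.3 percentage points, standard deviation
- at the start none of the solid substrate is in solution
- a reading or a percentage of target counts all its forms, free or not

* target, in percent of the solid substrate first charged, at 2.0 d
* which option adds most target ("none" when 2 percentage points or less is all one gets) (spring / midnight / noon / none)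
* target present, in percent of the solid substrate first charged, after spring
* target present, in percent of the solid substrate first charged, after noon

I keep the books on the coupling partner. The flask holds 0.0900 M of it, and this charge per litre is my partner budget, b. I assume that each target costs one coupling partner. So birch, the same flask followed so far, had paid at least 0.0319 M by its first reading at 8.00 h.

Of that, 0.0268 M still stands as target at 40.0 h. The 6.8 percentage points that left target stay paid for. At that first reading the budget therefore holds up to 0.0581 M unposted, either still in solution or lost some other way, and the readings do not show which.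

From 25.0 h to 40.0 h target moves by 0.5 points, against a scatter of 0.3 points. The cedar run, more dilute and hotter, also flattens, but lower, at 31.0%. I therefore expect about 35.7% now and no gain from noon. My books do not tell how much solid substrate stands ready for fresh coupling partner, so I commit to no figure for spring.

The forecast gives 35.7% now, 35.5% after noon and 8% after spring, with none as the best option. Its ground for spring: “Adding more partner would then restart the consumption.”

The flask gives 35.8% now, 35.8% after noon and 35.9% after spring. The best option is midnight, which adds 5.7 points, while spring adds 0.067 points.

    solid product ⇌ target, rate k1*(cs1 - [target]) while solid is left; crystals form when [target] > cs1 (solubility = 35.0 mM, k = 0.00126 s⁻¹)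
    2 dissolved substrate → side product (k = 0.00699 L mol⁻¹ s⁻¹, Ea = 76.0 kJ mol⁻¹)
    coupling partner → decomposed reagent (k = 5.24 × 10⁻⁵ s⁻¹, Ea = 98.0 kJ mol⁻¹)
    target ⇌ isomer of the product (K = 0.695, k = 2.21 × 10⁻⁵ s⁻¹, Ea = 100 kJ mol⁻¹, ΔH = −21.0 kJ mol⁻¹)
    solid substrate ⇌ dissolved substrate, rate k5*(cs5 - [dissolved substrate]) while solid is left; crystals form when [dissolved substrate] > cs5 (solubility = 32.0 mM, k = 0.00247 s⁻¹)
    dissolved substrate + coupling partner → target (k = 0.00688 L mol⁻¹ s⁻¹, Ea = 64.0 kJ mol⁻¹)
    (constants at 70 °C)

At 48.0 h the flask's books close: target at 35.8% and isomer of the product at 24.9% of the solid substrate hold 0.0455 M, and decomposed reagent holds 0.0445 M, together 0.0900 M against b = 0.0900 M. Coupling partner stands at 0% of its charge, solid substrate at 0% and dissolved substrate at 0.118%. The neighbour flask, charged with 0.480 equiv of coupling partner, has b = 0.0360 M, below its 0.075 M of solid substrate, which makes coupling partner the limiting reagent by charge. There, at 48.0 h, coupling partner stands at 0% of its charge, target at 18.0% and isomer of the product at 12.5% hold 0.0229 M, and decomposed reagent holds 0.0131 M, together 0.0360 M against b = 0.0360 M, while side product stands at 69.0% of the solid substrate.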